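**Plan**
Retrosynthetic cuts: C4=C3 (aldehyde Mannich methylenation); C11=C13 (amine elimination); lactone O8–C12 and the C8/C9 diol; C7–C11 ([3,3] shift from a C9 allylic ester); the C6 ester; then the C5–C10 ring bond (retro-semipinacol), C9–C10 (alkenyl addition) and C5–C4 (hydrazone alkylation).
Forward order: cyclopentanone → (S)-2-alkylcyclopentanone → 1-alkenylcyclopentanol → 2,3-epoxy alcohol → ring expansion of the five-membered C5–C6–C7–C8–C9 ring to the cyclohexanone by insertion of C10, with closure of the oxirane → enone → enedione → C6 ester → C9 allylic ester → Ireland–Claisen → diol and lactone → two methylenations.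
Enabling feature: the C9 carbinol, the quaternary ring carbon C10 and the oxirane oxygen on C1 form a 1,3-dioxygenated array across a quaternary centre of the cyclohexane, which is the retron of a 2,3-epoxy-alcohol semipinacol ring expansion of a cyclopentanol.
Stereochemistry: C5 from SAMP alkylation; C10 and C1 from Sharpless epoxidation, relayed by anti migration; C6 and C9 by α-face hydride delivery; C7 by suprafacial [3,3] transfer from C9; C8/C9 by α-face dihydroxylation; the side-chain centre from (S)-2-methylbutanoic acid.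

Key step: step 8

Remark: ring atoms are named by elemanolide numbering (C9 carbinol, C10 quaternary, C5 carrying C4/C15, then C6, C7, C8; C1/C2 oxirane; C11–C13 lactone); β is the face of the C10 methyl group and α the opposite face; TBS = tert-butyldimethylsilyl.

Step 1
Reactants: 1 cyclopentanone; 2 SAMP, (S)-1-amino-2-(methoxymethyl)pyrrolidine
Product: 3 cyclopentanone SAMP hydrazone
Conditions: neat, 60 °C, then removal of water under vacuum
Reagents that add atoms: none
Why: Condensation of the ketone with the hydrazine auxiliary (hydrazone formation) is driven by loss of water and forms no stereocentre.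

Step 2
Reactants: 3 cyclopentanone SAMP hydrazone; 4 tert-butyl(2-iodoethoxy)dimethylsilane
Product: 6 (2S)-2-[2-(TBSO)ethyl]cyclopentanone SAMP hydrazone, via lithium azaenolate 5 (not isolated)
Conditions: LDA, THF, 0 °C; then 4, −95 °C → rt
Reagents that add atoms: none
Why: Enders SAMP-hydrazone alkylation, in which the lithium-chelated azaenolate is alkylated on one face and should give the (S)-configured α-carbon, the future C5.

Step 3
Reactants: 6 alkylated SAMP hydrazone
Product: 7 (S)-2-[2-(TBSO)ethyl]cyclopentan-1-one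
Conditions: O3, CH2Cl2, −78 °C; N2 purge
Reagents that add atoms: ozone [O-][O+]=O
Why: Ozonolytic cleavage of the hydrazone C=N bond is neutral and cold, so the α-stereocentre of the ketone should survive.

Step 4
Reactants: 8 but-2-yn-1-ol
Product: 10 (Z)-3-iodobut-2-en-1-ol, via sodium cyclic alkenylalanate 9 (not isolated)
Conditions: Red-Al, Et2O/THF, 0 °C → rt; then I2, THF, −78 °C
Reagents that add atoms: iodine II
Why: Hydroxyl-directed trans-hydroalumination of the propargylic alcohol places aluminium at C3 cis to the CH2O group, and iodinolysis with retention should give only the (Z)-3-iodo allylic alcohol.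

Step 5
Reactants: 10 (Z)-3-iodobut-2-en-1-ol; 7 (S)-2-[2-(TBSO)ethyl]cyclopentan-1-one
Product: 12 (2S)-2-[2-(TBSO)ethyl]-1-[(Z)-4-hydroxybut-2-en-2-yl]cyclopentan-1-ol (both C1 epimers), via dilithio alkenyl alkoxide 11 (not isolated)
Conditions: n-BuLi (1 equiv), then t-BuLi (2 equiv), Et2O, −78 °C; anhydrous CeCl3, THF; then 7, −78 → 0 °C; aq. NH4Cl
Reagents that add atoms: none
Why: Iodine–lithium exchange on the lithium alkoxide keeps the olefin geometry and the derived organocerium reagent adds 1,2 to the enolisable ketone without epimerising its α-centre; the new carbinol centre is left uncontrolled because it is erased in step 8.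

Step 6
Reactants: 12 (Z)-allylic diol
Product: 13 {(2S,3S)-3-[(2S)-1-hydroxy-2-(2-(TBSO)ethyl)cyclopentyl]-3-methyloxiran-2-yl}methanol
Conditions: Ti(OiPr)4 (1 equiv), L-(+)-diisopropyl tartrate (1.2 equiv), TBHP, 4 Å MS, CH2Cl2, −20 °C
Reagents that add atoms: tert-butyl hydroperoxide CC(C)(C)OO
Why: Sharpless asymmetric epoxidation of the primary allylic alcohol is chemoselective for the allylic olefin and reagent-controlled, and L-(+)-tartrate should give the (2S,3S)-oxirane from both carbinol epimers.

Step 7
Reactants: 13 epoxy diol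
Product: 14 primary tosylate of 13
Conditions: TsCl, Et3N, DMAP (cat.), CH2Cl2, 0 °C
Reagents that add atoms: p-toluenesulfonyl chloride Cc1ccc(cc1)S(Cl)(=O)=O
Why: Sulfonylation is selective for the primary hydroxyl over the tertiary carbinol and turns C2 into the leaving group needed for the later oxirane closure.

Step 8
Reactants: 14 epoxy tosylate
Product: 16 epoxy ketone, 5β-[2-(TBSO)ethyl]-10β-methyl-10α-[(R)-oxiran-2-yl]cyclohexan-9-one, via hydroxy tosylate ketone 15 (not isolated)
Conditions: BF3·OEt2 (0.2 equiv), CH2Cl2, −78 °C; then K2CO3, MeOH, −78 → 0 °C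
Reagents that add atoms: none
Why: Coordination of BF3 to the oxirane oxygen weakens the C10–O bond at the fully substituted carbon, and the antiperiplanar C9–C5 ring bond of the cyclopentanol migrates to C10 while the carbinol oxygen becomes the C9 carbonyl, so the five-membered ring becomes the cyclohexanone by insertion of C10; this is the type-3 semipinacol (2,3-epoxy-alcohol) ring expansion, closely precedented for 1-(oxiranyl)cycloalkanols. The six-membered ring is therefore formed by a suprafacial 1,2-alkyl shift and not by a cyclisation, and the terminal oxirane is then closed by 3-exo-tet displacement of the primary tosylate by the liberated C1 alkoxide. C10 is set by inversion (the new C5–C10 bond forms anti to the departing oxirane oxygen), C1 keeps its Sharpless-derived C–O bond, C5 migrates with retention, and the C9 carbinol centre is destroyed, so both epimers of 14 converge on one ketone. The step needs migration of C5 in preference to C8 and cleavage at C10 in preference to C1: C5 is the more substituted α-carbon, C10 is the tertiary oxirane carbon, and C1 is deactivated by the adjacent tosyloxymethyl group. One operation thus delivers the quaternary C10, the C9 oxygen, the C5–C10 bond and the oxirane carbon C1 in the required relative and absolute configuration.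

Step 9
Reactants: 16 epoxy ketone
Product: 17 enone, C7=C8 unsaturated analogue of 16
Conditions: IBX (1.5 equiv), DMSO/fluorobenzene, 65 °C
Reagents that add atoms: none
Why: IBX dehydrogenation of a ketone proceeds through the only available enol (towards C8, as C10 is quaternary) and should give the enone without touching the oxirane or the silyl ether.

Step 10
Reactants: 17 enone
Product: 18 enedione, 6,9-dioxo-cyclohex-7-ene analogue of 17
Conditions: Rh2(cap)4 (1 mol %), aq. TBHP, 1,2-dichloroethane, 40 °C
Reagents that add atoms: tert-butyl hydroperoxide CC(C)(C)OO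
Why: Dirhodium caprolactamate-catalysed TBHP allylic oxidation converts the γ-methylene of a cyclohexenone into a carbonyl (enone to ene-1,4-dione), and C6 is the only allylic position.

Step 11
Reactants: 18 enedione
Product: 19 6β-hydroxy enone
Conditions: NaBH4 (0.4 equiv), CeCl3·7H2O, MeOH, −78 °C
Reagents that add atoms: none
Why: Luche 1,2-reduction should take the less hindered C6 carbonyl (C9 is flanked by the quaternary C10), with hydride arriving from the α face, away from the vicinal C5 side chain and the 1,3-related C10 methyl group (the 6-oxo-steroid situation), to give the axial 6β-alcohol.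

Step 12
Reactants: 19 6β-hydroxy enone; 20 (S)-2-methylbutanoic acid
Product: 21 6β-[(S)-2-methylbutanoyloxy] enone
Conditions: DCC, DMAP (0.1 equiv), CH2Cl2, 0 °C → rt
Reagents that add atoms: none
Why: Steglich esterification of the only free hydroxyl proceeds with retention at C6 and, with catalytic DMAP at low temperature, should not racemise the α-branched acid.

Step 13
Reactants: 21 ester enone
Product: 22 9β-allylic alcohol
Conditions: NaBH4, CeCl3·7H2O, MeOH, −40 °C
Reagents that add atoms: none
Why: Luche 1,2-reduction of the remaining enone, in which the β face carries the C10 methyl, the C5 side chain and the C6 ester, so hydride should add from the α face and give the 9β-alcohol needed for chirality transfer.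

Step 14
Reactants: 22 9β-allylic alcohol; 23 3-(dimethylamino)propanoic acid hydrochloride
Product: 24 9β-[3-(dimethylamino)propanoyloxy] 6β-[(S)-2-methylbutanoyloxy] diester
Conditions: DCC, Et3N, DMAP, CH2Cl2, rt
Reagents that add atoms: none
Why: Steglich esterification of the hindered allylic alcohol installs the three-carbon acyl unit (future C11, C12, C13) as a β-amino ester, a latent acrylate.

Step 15
Reactants: 24 diester
Product: 27 amino acid with the C7β side chain CH(CH2NMe2)CO2H and a C8=C9 olefin, via silyl ketene acetal 25 (not isolated), via trimethylsilyl ester 26 (not isolated)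
Conditions: LiHMDS (1.2 equiv), TMSCl, THF, −78 °C → 60 °C; pH 7 buffer
Reagents that add atoms: none
Why: Ireland–Claisen rearrangement, in which kinetic enolisation at the unhindered α-CH2 of the amino ester (the tertiary α-CH of the 2-methylbutanoate is much slower) and O-silylation give the ketene acetal, whose suprafacial [3,3] shift converts the 9β C–O bond into the 7β C–C bond and moves the olefin to C8=C9.

Step 16
Reactants: 27 amino acid
Product: 29 trans-fused 8α,12-lactone with free 9α-hydroxyl and an α-(dimethylaminomethyl) group, via 8α,9α-diol acid 28 (not isolated)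
Conditions: OsO4 (5 mol %), NMO, acetone/H2O, rt; then DCC, CH2Cl2, rt
Reagents that add atoms: N-methylmorpholine N-oxide (terminal oxidant for catalytic OsO4) C[N+]1([O-])CCOCC1; water O
Why: Upjohn dihydroxylation should occur on the α face, anti to the new C7 substituent and the pseudo-axial C10 methyl group, and carbodiimide activation then closes the γ-lactone by 5-exo-trig attack of the 8-hydroxyl, since the 9-hydroxyl is trans-1,3 to the side chain and cannot reach.

Step 17
Reactants: 29 lactone Mannich base
Product: 31 α-methylene lactone silyl ether, via trimethylammonium iodide 30 (not isolated)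
Conditions: MeI, MeCN, rt; then aq. NaHCO3, EtOAc
Reagents that add atoms: none
Why: Quaternisation of the Mannich base and E1cB loss of trimethylamine under bicarbonate is the standard last stage of α-methylene lactone synthesis and needs no strong base, so the C6 ester is safe.

Step 18
Reactants: 31 α-methylene lactone silyl ether
Product: 32 primary alcohol (C15–OH)
Conditions: HF·pyridine, pyridine, THF, 0 °C
Reagents that add atoms: none
Why: Fluoride-mediated cleavage of the primary TBS ether under buffered conditions should spare the oxirane, the esters and the conjugated lactone.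

Step 19
Reactants: 32 primary alcohol
Product: 33 aldehyde (C15 = CHO)
Conditions: TEMPO (0.1 equiv), PhI(OAc)2, CH2Cl2, rt
Reagents that add atoms: none
Why: TEMPO/PhI(OAc)2 oxidation is selective for primary over hindered secondary alcohols, so only C15 is oxidised and the axial neopentyl 9-hydroxyl remains.

Step 20
Reactants: 33 aldehyde
Product: 35 CNP0593558.1 (target), via β-amino aldehyde Mannich base 34 (not isolated)
Conditions: Eschenmoser's salt (3 equiv), Et3N, CH2Cl2, rt
Reagents that add atoms: N,N-dimethylmethyleneiminium iodide (Eschenmoser's salt) C=[N+](C)C.[I-]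
Why: Mannich α-methylenation of the aldehyde, in which aminomethylation at C4 through the enol is followed by spontaneous β-elimination of dimethylamine to give the 2-substituted acrolein without a strong base.

**Compound list**
1 | cyclopentanone | O=C1CCCC1 | starting material
2 | SAMP, (S)-1-amino-2-(methoxymethyl)pyrrolidine | COC[C@@H]1CCCN1N | starting material
3 | cyclopentanone SAMP hydrazone | COC[C@@H]1CCCN1N=C1CCCC1 | intermediate
4 | tert-butyl(2-iodoethoxy)dimethylsilane | C[Si](C)(OCCI)C(C)(C)C | starting material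
5 | lithium azaenolate of 3 | COC[C@@H]1CCCN1N([Li])C1=CCCC1 | intermediate
6 | (2S)-2-[2-(TBSO)ethyl]cyclopentanone SAMP hydrazone | COC[C@@H]1CCCN1N=C1CCC[C@H]1CCO[Si](C)(C)C(C)(C)C | intermediate
7 | (S)-2-[2-(tert-butyldimethylsilyloxy)ethyl]cyclopentan-1-one | O=C1CCC[C@H]1CCO[Si](C)(C)C(C)(C)C | intermediate
8 | but-2-yn-1-ol | CC#CCO | starting material
9 | sodium cyclic alkenylalanate (2,2-bis(2-methoxyethoxy)-3-methyl-1,2-oxaaluminacyclopent-3-enide) | CC1=CCO[Al-]1(OCCOC)OCCOC.[Na+] | intermediate
10 | (Z)-3-iodobut-2-en-1-ol | C/C(I)=C/CO | intermediate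
11 | dilithio (E)-3-lithiobut-2-en-1-olate | C/C([Li])=C/CO[Li] | intermediate
12 | (2S)-2-[2-(TBSO)ethyl]-1-[(Z)-4-hydroxybut-2-en-2-yl]cyclopentan-1-ol, both C1 epimers | OC/C=C(/C)C1(O)CCC[C@H]1CCO[Si](C)(C)C(C)(C)C | intermediate
13 | {(2S,3S)-3-[(2S)-1-hydroxy-2-(2-(TBSO)ethyl)cyclopentyl]-3-methyloxiran-2-yl}methanol | OC[C@@H]1O[C@]1(C)C1(O)CCC[C@H]1CCO[Si](C)(C)C(C)(C)C | intermediate
14 | primary tosylate of 13 | Cc1ccc(cc1)S(=O)(=O)OC[C@@H]1O[C@]1(C)C1(O)CCC[C@H]1CCO[Si](C)(C)C(C)(C)C | intermediate
15 | 5β-[2-(TBSO)ethyl]-10β-methyl-10α-[(1R)-1-hydroxy-2-(tosyloxy)ethyl]cyclohexan-9-one | O=C1CCC[C@@H](CCO[Si](C)(C)C(C)(C)C)[C@]1(C)[C@@H](O)COS(=O)(=O)c1ccc(C)cc1 | intermediate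
16 | 5β-[2-(TBSO)ethyl]-10β-methyl-10α-[(R)-oxiran-2-yl]cyclohexan-9-one | O=C1CCC[C@@H](CCO[Si](C)(C)C(C)(C)C)[C@]1(C)[C@@H]1CO1 | intermediate
17 | 7,8-didehydro enone of 16 | O=C1C=CC[C@@H](CCO[Si](C)(C)C(C)(C)C)[C@]1(C)[C@@H]1CO1 | intermediate
18 | cyclohex-7-ene-6,9-dione (enedione) | O=C1C=CC(=O)[C@@H](CCO[Si](C)(C)C(C)(C)C)[C@]1(C)[C@@H]1CO1 | intermediate
19 | 6β-hydroxy enone | O=C1C=C[C@@H](O)[C@@H](CCO[Si](C)(C)C(C)(C)C)[C@]1(C)[C@@H]1CO1 | intermediate
20 | (S)-2-methylbutanoic acid | CC[C@H](C)C(=O)O | starting material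
21 | 6β-[(S)-2-methylbutanoyloxy] enone | O=C1C=C[C@@H](OC(=O)[C@@H](C)CC)[C@@H](CCO[Si](C)(C)C(C)(C)C)[C@]1(C)[C@@H]1CO1 | intermediate
22 | 9β-hydroxy-6β-[(S)-2-methylbutanoyloxy]cyclohex-7-ene | O[C@H]1C=C[C@@H](OC(=O)[C@@H](C)CC)[C@@H](CCO[Si](C)(C)C(C)(C)C)[C@]1(C)[C@@H]1CO1 | intermediate
23 | 3-(dimethylamino)propanoic acid hydrochloride | CN(C)CCC(=O)O.Cl | starting material
24 | 9β-[3-(dimethylamino)propanoyloxy] diester | CN(C)CCC(=O)O[C@H]1C=C[C@@H](OC(=O)[C@@H](C)CC)[C@@H](CCO[Si](C)(C)C(C)(C)C)[C@]1(C)[C@@H]1CO1 | intermediate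
25 | trimethylsilyl ketene acetal of 24 | CN(C)CC=C(O[Si](C)(C)C)O[C@H]1C=C[C@@H](OC(=O)[C@@H](C)CC)[C@@H](CCO[Si](C)(C)C(C)(C)C)[C@]1(C)[C@@H]1CO1 | intermediate
26 | trimethylsilyl ester of 27 | CN(C)CC(C(=O)O[Si](C)(C)C)[C@@H]1C=C[C@@](C)([C@@H]2CO2)[C@H](CCO[Si](C)(C)C(C)(C)C)[C@@H]1OC(=O)[C@@H](C)CC | intermediate
27 | 7β-[1-carboxy-2-(dimethylamino)ethyl]cyclohex-8-ene amino acid (C11 epimers) | CN(C)CC(C(=O)O)[C@@H]1C=C[C@@](C)([C@@H]2CO2)[C@H](CCO[Si](C)(C)C(C)(C)C)[C@@H]1OC(=O)[C@@H](C)CC | intermediate
28 | 8α,9α-diol acid | CN(C)CC(C(=O)O)[C@@H]1[C@@H](O)[C@@H](O)[C@@](C)([C@@H]2CO2)[C@H](CCO[Si](C)(C)C(C)(C)C)[C@@H]1OC(=O)[C@@H](C)CC | intermediate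
29 | trans-fused 8α,12-lactone with 9α-OH and 11-(dimethylaminomethyl) | CN(C)CC1C(=O)O[C@@H]2[C@@H]1[C@@H](OC(=O)[C@@H](C)CC)[C@@H](CCO[Si](C)(C)C(C)(C)C)[C@](C)([C@@H]1CO1)[C@@H]2O | intermediate
30 | trimethylammonium iodide of 29 | C[N+](C)(C)CC1C(=O)O[C@@H]2[C@@H]1[C@@H](OC(=O)[C@@H](C)CC)[C@@H](CCO[Si](C)(C)C(C)(C)C)[C@](C)([C@@H]1CO1)[C@@H]2O.[I-] | intermediate
31 | α-methylene lactone with C15–OTBS | C=C1C(=O)O[C@@H]2[C@@H]1[C@@H](OC(=O)[C@@H](C)CC)[C@@H](CCO[Si](C)(C)C(C)(C)C)[C@](C)([C@@H]1CO1)[C@@H]2O | intermediate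
32 | α-methylene lactone with C15–OH | C=C1C(=O)O[C@@H]2[C@@H]1[C@@H](OC(=O)[C@@H](C)CC)[C@@H](CCO)[C@](C)([C@@H]1CO1)[C@@H]2O | intermediate
33 | α-methylene lactone with C15 aldehyde | C=C1C(=O)O[C@@H]2[C@@H]1[C@@H](OC(=O)[C@@H](C)CC)[C@@H](CC=O)[C@](C)([C@@H]1CO1)[C@@H]2O | intermediate
34 | β-(dimethylamino) aldehyde Mannich base | C=C1C(=O)O[C@@H]2[C@@H]1[C@@H](OC(=O)[C@@H](C)CC)[C@@H](C(CN(C)C)C=O)[C@](C)([C@@H]1CO1)[C@@H]2O | intermediate
35 | CNP0593558.1 | C=C1C(=O)O[C@@H]2[C@@H]1[C@@H](OC(=O)[C@@H](C)CC)[C@@H](C(=C)C=O)[C@](C)([C@@H]1CO1)[C@@H]2O | target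

**Totals**
Total step count: 20. Longest linear sequence: 19 steps (steps 1–3 and 5–20; step 4 is a one-step branch).

**Steps most likely to fail**
1. Step 6. The epoxidation may turn over slowly or show weak facial selectivity, because the bulky tertiary carbinol sits cis to the hydroxymethyl group on the olefin. The fallback puts the carbinol trans and compensates by inverting the oxirane carbon at the end. It sets out from 7: addition of ethynylmagnesium bromide (CeCl3) gives the propargylic alcohol F1; zirconium-catalysed methylalumination (AlMe3, Cp2ZrCl2) with paraformaldehyde quench gives the (E)-allylic diol F2; Sharpless epoxidation with D-(−)-diisopropyl tartrate, now on a geraniol-type olefin, gives the trans epoxy diol F3; Ac2O/pyridine gives the primary acetate F4; BF3·OEt2 gives the ring-expanded hydroxy ketone acetate F5, epimeric at C1 with the main series; MsCl/Et3N gives the secondary mesylate F6; K2CO3/MeOH removes the acetate and the primary alkoxide displaces the mesylate with inversion, which returns to 16.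
2. Step 11. Hydride may be delivered to the β face of C6, or the C9 carbonyl may compete. The fallback introduces the C6 oxygen as an electrophile and corrects the configuration by substitution. It sets out from 17: LDA/TMSCl gives the trimethylsilyl dienol ether F7; mCPBA (vinylogous Rubottom oxidation) adds oxygen from the open α face to give the 6α-hydroxy enone F8; Mitsunobu esterification (PPh3, DIAD) with 20 inverts C6 and returns to 21.
3. Step 13. Hydride delivery from the β face would give the 9α-alcohol and, after step 15, the wrong configuration at C7. The fallback replaces substrate control by catalyst control: Corey–Bakshi–Shibata reduction of 21 with (R)-2-methyl-CBS-oxazaborolidine and catecholborane, in which the quaternary C10 side is the large substituent and hydride is predicted to come from the α face, returns to 22 and makes no new compound (F0).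

**Further compounds**
F1 | step 6 | (2S)-1-ethynyl-2-[2-(TBSO)ethyl]cyclopentan-1-ol | C#CC1(O)CCC[C@H]1CCO[Si](C)(C)C(C)(C)C
F2 | step 6 | (2S)-2-[2-(TBSO)ethyl]-1-[(E)-4-hydroxybut-2-en-2-yl]cyclopentan-1-ol | OC/C=C(\C)C1(O)CCC[C@H]1CCO[Si](C)(C)C(C)(C)C
F3 | step 6 | {(2R,3S)-3-[(2S)-1-hydroxy-2-(2-(TBSO)ethyl)cyclopentyl]-3-methyloxiran-2-yl}methanol | OC[C@H]1O[C@]1(C)C1(O)CCC[C@H]1CCO[Si](C)(C)C(C)(C)C
F4 | step 6 | primary acetate of F3 | CC(=O)OC[C@H]1O[C@]1(C)C1(O)CCC[C@H]1CCO[Si](C)(C)C(C)(C)C
F5 | step 6 | 5β-[2-(TBSO)ethyl]-10β-methyl-10α-[(1S)-2-acetoxy-1-hydroxyethyl]cyclohexan-9-one | O=C1CCC[C@@H](CCO[Si](C)(C)C(C)(C)C)[C@]1(C)[C@H](O)COC(C)=O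
F6 | step 6 | secondary mesylate of F5 | O=C1CCC[C@@H](CCO[Si](C)(C)C(C)(C)C)[C@]1(C)[C@H](OS(C)(=O)=O)COC(C)=O
F7 | step 11 | 9-(trimethylsilyloxy)cyclohexa-6,8-diene (silyl dienol ether of 17) | C[Si](C)(C)OC1=CC=C[C@@H](CCO[Si](C)(C)C(C)(C)C)[C@]1(C)[C@@H]1CO1
F8 | step 11 | 6α-hydroxy enone | O=C1C=C[C@H](O)[C@@H](CCO[Si](C)(C)C(C)(C)C)[C@]1(C)[C@@H]1CO1
F0 | step 13 | none | none
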